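Late in Saturday's run, at 50.0 s, the flask reads 72% ring and 12% starting material. In these flasks starting material is fed over 25 s into a stirred solution that holds a protic impurity, and ring forms.

| flask | starting material | protic impurity | remark | time |
|---|---|---|---|---|
| Saturday's | 0.067 M (fed, over 25 s) | 0.40 mM | run made earlier; the fed solution adds 0.10 times the starting volume |  |
| alpha | 0.10 M (fed, over 25 s) | 0.400 mM | the fed solution adds 0.10 times the starting volume | 4.0 min |
| zeta | 0.10 M (fed, over 25 s) | 0.600 mM | the fed solution adds 0.10 times the starting volume | 4.0 min |
| gamma | 0.10 M (fed, over 25 s) | 0.800 mM | the fed solution adds 0.10 times the starting volume | 4.0 min |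
| eta | 0.10 M (fed, over 25 s) | 1.20 mM | the fed solution adds 0.10 times the starting volume | 4.0 min |
| epsilon | 0.10 M (fed, over 25 s) | 2.00 mM | the fed solution adds 0.10 times the starting volume | 4.0 min |

- Saturday's (time / s: ring / %, starting material / %): 10.0: 13, 24; 20.0: 35, 40; 30.0: 61, 31; 40.0: 65, 17; 50.0: 72, 12

(readings scatter by 2 percentage points)

- charges are per starting volume, the dose included; the dosed solution carries all of it
- a reading or a percentage of ring counts all its forms, free or not
- "hardly changes" means that all values lie within two and a half points (for a concentration: within two and a half percent of the largest)
- percentages count the whole charge, also what has not yet gone in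
- no earlier run changes the charge of protic impurity; that part of a forecast is a guess

- amount of ring at the end, in percent of the starting material charged for alpha, zeta, gamma, eta, epsilon, in this order
- how the row runs (falls, then rises / hardly changes / falls all the way / rises, then falls / rises all the way)

We read Saturday's table from the bottom up. At 50.0 s ring and starting material add up to 84.0%, and at 40.0 s to 82.0%. At 30.0 s, just after the feed, they add up to 92.0%. So 16.0% of the charge is unread in the last row. Ring is still climbing there, so we commit to no level from these readings.

What the impurity costs is a guess, as no earlier run changes its charge. Saturday's 0.40 mM over 0.067 M is 0.597%, and the readings scatter by 2 percentage points, so its effect is lost in the scatter. For alpha, 0.400 mM over 0.10 M gives 0.400%. We call this the impurity share, protic impurity charged over starting material charged.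

Our guess is that each impurity takes one starting material. The impurity is then the limiting reagent of that step, since its largest charge is smaller than the charge of starting material. Epsilon's share is 2.00%, so we expect ring to fall by 1.6 points from alpha to epsilon. That lies inside the margin for "hardly changes".

The forecast gives 77%, 76.8%, 76.6%, 76.2% and 75.4%, and says the row hardly changes. Its ground for the shape is ours: “so ring falls by less than 2 points”.

The flask gives 89.6%, 89.4%, 89.2%, 88.8% and 88.0%, and the row hardly changes.

    starting material ⇌ ring (K = 1.80, k = 0.0850 /s)
    2 starting material ⇌ open dimer (K = 31.0 /M, k = 0.410 /M/s)
    crystals ⇌ ring, rate k3*(cs3 - [ring]) while solid is left; crystals form when [ring] > cs3 (solubility = 10.0 mM, k = 6.30 /s)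
    starting material + protic impurity → quenched substrate (k = 12.0 /M/s)

In alpha the quenched substrate ends at 0.400%, matching the share of 0.400%, with protic impurity at 0%. In epsilon it ends at 2.00%, matching 2.00%, and ring's fall of 1.6 points matches the reckoned 1.6 points. The level is another matter: alpha stands 13 points above the forecast. The main reason for alpha's high level of ring is the low solubility of ring, which puts 78.6% into crystals in alpha at 4.00 min. The same alpha flask without that low solubility ends at 43.3% ring.

Readings and results were computed with constants of no real substance; scatter was added.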